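**Plan**

- Retrosynthetic cuts, in order: the aryl MOM ether; the C6–alkenyl bond (Suzuki); the oxepine C2′–O aryl ether bond; the two pyranone bonds C3–C4 and O1–C2 in one operation; the aryl–alkyne bond (Sonogashira); the C–C bond made by acetylide opening of an epoxide.
- Enabling feature: ring C is a 4-pyranone whose acyl carbon C4 sits on ring A ortho to the phenolic oxygen O1, and whose C2=C3 bond carries ring B on C2 and a CH2 group on C3. This is the pattern of a salicylaldehyde joined across an aryl alkyl alkyne.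
- Forward order: rings A and B come from the starting materials; ring C is closed by the annulation (step 7), the oxepine next (step 9); then the alkenyl chain is attached at C6 and the phenol is freed.
- Stereochemistry: the single (S) stereocenter comes from methyl (S)-glycidate and none of its bonds is broken afterwards. The (E) alkene comes from syn hydroboration of 3-methylbut-1-yne.

Key step: step 7

Remark: flavone locants are used (ring A C5–C8, pyranone O1–C4, ring B C1′–C6′). The diol is carried as a cyclic carbonate, which is removed by base, so that its release cannot endanger the acid-labile MOM ether. 3-Bromo-4-iodophenol and methyl (S)-glycidate are taken as purchasable.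

**Route**

Step 1
Reactants: 1 2,4,6-trihydroxybenzaldehyde
Product: 2 2,6-dihydroxy-4-methoxybenzaldehyde
Conditions: MeI (1.0 equiv), K2CO3 (1.0 equiv), acetone, 0 to 25 °C
Reagents that add atoms: iodomethane, CI
Why: Williamson O-methylation under base-limited conditions: the 4-OH, para to the formyl group and not held in the intramolecular hydrogen bond, is the most acidic and most accessible phenol, so it should be alkylated ahead of the two ortho hydroxyls.

Step 2
Reactants: 3 3-bromo-4-iodophenol
Product: 4 2-bromo-1-iodo-4-(methoxymethoxy)benzene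
Conditions: MOMCl (1.3 equiv), iPr2NEt (1.5 equiv), CH2Cl2, 0 to 25 °C
Reagents that add atoms: chloromethyl methyl ether, COCCl
Why: Routine O-alkylation of the phenol with MOMCl (MOM ether formation); both carbon–halogen bonds are inert and the acetal should survive every basic and metal-catalysed step that follows.

Step 3
Reactants: 5 methyl (2S)-oxirane-2-carboxylate (methyl (S)-glycidate)
Product: 7 2-[(2S)-oxiran-2-yl]propan-2-ol, via 1-[(2S)-oxiran-2-yl]ethan-1-one 6 (not isolated)
Conditions: MeMgBr (2.2 equiv), THF, −78 to −20 °C; then H2O/NH4Cl; the volatile product is carried on as a dried concentrate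
Reagents that add atoms: methylmagnesium bromide, C[Mg]Br
Why: Double Grignard addition to the ester, which at low temperature is much faster than attack on the epoxide; the C–O and C–H bonds of the stereocenter are untouched, so the (S) configuration of 5 is carried into 7.

Step 4
Reactants: 7 2-[(2S)-oxiran-2-yl]propan-2-ol
Product: 8 (3S)-2-methylhex-5-yne-2,3-diol
Conditions: LiC≡CH·H2NCH2CH2NH2 (3 equiv), DMSO, 0 to 25 °C; then H2O
Reagents that add atoms: lithium acetylide–ethylenediamine complex, [Li+].[C-]#C.NCCN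
Why: SN2 opening of the terminal epoxide by acetylide at the unsubstituted CH2 carbon (the tertiary alkoxide is a spectator), so the configured carbon keeps its C–O bond and its (S) descriptor.

Step 5
Reactants: 8 (3S)-2-methylhex-5-yne-2,3-diol
Product: 10 (5S)-4,4-dimethyl-5-(prop-2-yn-1-yl)-1,3-dioxolan-2-one, via (3S)-2-hydroxy-2-methylhex-5-yn-3-yl 1H-imidazole-1-carboxylate 9 (not isolated)
Conditions: 1,1′-carbonyldiimidazole (1.5 equiv), toluene, 80 °C
Reagents that add atoms: 1,1′-carbonyldiimidazole, O=C(n1ccnc1)n1ccnc1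
Why: Carbonylation of a 1,2-diol with CDI: O-acylation of the secondary hydroxyl and 5-exo-trig attack of the tertiary hydroxyl on the acyl imidazole give the cyclic carbonate, a base-labile mask that is inert to the oxidative annulation and orthogonal to the MOM ether.

Step 6
Reactants: 4 2-bromo-1-iodo-4-(methoxymethoxy)benzene; 10 (5S)-4,4-dimethyl-5-(prop-2-yn-1-yl)-1,3-dioxolan-2-one
Product: 11 (5S)-5-{3-[2-bromo-4-(methoxymethoxy)phenyl]prop-2-yn-1-yl}-4,4-dimethyl-1,3-dioxolan-2-one
Conditions: Pd(PPh3)2Cl2 (2 mol %), CuI (4 mol %), Et3N, THF, 25 °C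
Reagents that add atoms: none
Why: Sonogashira coupling: zerovalent palladium inserts into the C–I bond at room temperature far faster than into the ortho C–Br bond, which is kept for the oxepine closure.

Step 7
Reactants: 2 2,6-dihydroxy-4-methoxybenzaldehyde (1.2 equiv); 11 (5S)-5-{3-[2-bromo-4-(methoxymethoxy)phenyl]prop-2-yn-1-yl}-4,4-dimethyl-1,3-dioxolan-2-one
Product: 12 2-[2-bromo-4-(methoxymethoxy)phenyl]-3-{[(4S)-5,5-dimethyl-2-oxo-1,3-dioxolan-4-yl]methyl}-5-hydroxy-7-methoxy-4H-chromen-4-one
Conditions: [Cp*RhCl2]2 (2.5 mol %), Cu(OAc)2 (2.1 equiv), o-xylene, 120 °C, N2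
Reagents that add atoms: none
Why: Acetate-assisted formation of a rhodium phenoxide and cleavage of the formyl C–H give a five-membered acyl rhodacycle; the alkyne inserts into the Rh–acyl bond with its CH2-bearing carbon bonding to the acyl carbon (C3–C4) and its aryl-bearing carbon staying on rhodium, and C–O reductive elimination from the seven-membered oxarhodacycle forms O1–C2, after which Cu(OAc)2 returns monovalent rhodium to the trivalent state. The closest known reaction is the rhodium-catalysed oxidative coupling of salicylaldehydes with internal alkynes to 2,3-disubstituted chromones (aldehyde C–H/O–H annulation). The pyranone closes as a formal (4+2) annulation, its last bond (O1–C2) being made by reductive elimination inside the metallacycle. No stereocenter is formed, and the carbonate stereocenter two atoms from the alkyne takes no part. The step needs regioselective insertion (aryl carbon next to oxygen), which the aryl alkyl substitution of 11 should secure because rhodium prefers the aryl-substituted, conjugation-stabilised alkenyl carbon, a bias reinforced by the para methoxymethoxy donor; no site selectivity is needed on the aldehyde because 2 is symmetric, the second hydroxyl simply becoming the 5-OH. The C–Br bond, the carbonate and the MOM ether should be inert to trivalent rhodium and Cu(OAc)2.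

Step 8
Reactants: 12 2-[2-bromo-4-(methoxymethoxy)phenyl]-3-{[(4S)-5,5-dimethyl-2-oxo-1,3-dioxolan-4-yl]methyl}-5-hydroxy-7-methoxy-4H-chromen-4-one
Product: 13 2-[2-bromo-4-(methoxymethoxy)phenyl]-3-[(2S)-2,3-dihydroxy-3-methylbutyl]-5-hydroxy-7-methoxy-4H-chromen-4-one
Conditions: K2CO3 (0.5 equiv), MeOH, 25 °C
Reagents that add atoms: none
Why: Base-catalysed transesterification of the cyclic carbonate with methanol frees the diol as dimethyl carbonate, conditions under which the MOM ether, the aryl bromide and the flavone core are stable and the stereocenter is not touched.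

Step 9
Reactants: 13 2-[2-bromo-4-(methoxymethoxy)phenyl]-3-[(2S)-2,3-dihydroxy-3-methylbutyl]-5-hydroxy-7-methoxy-4H-chromen-4-one
Product: 14 (6S)-9-hydroxy-6-(2-hydroxypropan-2-yl)-11-methoxy-3-(methoxymethoxy)-6,7-dihydro-8H-chromeno[3,2-d][1]benzoxepin-8-one (the flavone of 13 with the secondary oxygen bonded to C2′; ring O–C2′–C1′–C2–C3–CH2–CH)
Conditions: CuI (10 mol %), 3,4,7,8-tetramethyl-1,10-phenanthroline (20 mol %), Cs2CO3 (2.5 equiv), toluene (0.02 M), 110 °C
Reagents that add atoms: none
Why: Intramolecular copper-catalysed Ullmann-type C–O coupling of an aliphatic alcohol with an aryl bromide: the secondary alkoxide closes the seven-membered ring onto C2′ (the tertiary one would need an eight-membered ring), and since the O–C bond of the stereocenter is not broken the (S) configuration is retained.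

Step 10
Reactants: 14 (6S)-9-hydroxy-6-(2-hydroxypropan-2-yl)-11-methoxy-3-(methoxymethoxy)-6,7-dihydro-8H-chromeno[3,2-d][1]benzoxepin-8-one
Product: 15 (6S)-9-hydroxy-6-(2-hydroxypropan-2-yl)-10-iodo-11-methoxy-3-(methoxymethoxy)-6,7-dihydro-8H-chromeno[3,2-d][1]benzoxepin-8-one (iodine at flavone C6)
Conditions: BnMe3N·ICl2 (1.05 equiv), CaCO3 (1.5 equiv), CH2Cl2–MeOH (5:2), 25 °C
Reagents that add atoms: benzyltrimethylammonium dichloroiodate, C[N+](C)(C)Cc1ccccc1.Cl[I-]Cl
Why: Electrophilic aromatic iodination with BnMe3N·ICl2 under carbonate buffering, a reagent that iodinates phenols but not aryl ethers at room temperature, is directed ortho to the chelated 5-OH, that is to C6, as is usual for 5-hydroxy-7-alkoxyflavones.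

Step 11
Reactants: 16 3-methylbut-1-yne
Product: 17 4,4,5,5-tetramethyl-2-[(1E)-3-methylbut-1-en-1-yl]-1,3,2-dioxaborolane
Conditions: pinacolborane (1.05 equiv), Cp2Zr(H)Cl (5 mol %), Et3N (10 mol %), CH2Cl2, sealed vessel, 25 to 40 °C
Reagents that add atoms: pinacolborane (4,4,5,5-tetramethyl-1,3,2-dioxaborolane), CC1(C)OBOC1(C)C
Why: Zirconocene hydride-catalysed hydroboration of a terminal alkyne with pinacolborane: syn addition with boron on the terminal carbon fixes the (E) geometry.

Step 12
Reactants: 15 (6S)-9-hydroxy-6-(2-hydroxypropan-2-yl)-10-iodo-11-methoxy-3-(methoxymethoxy)-6,7-dihydro-8H-chromeno[3,2-d][1]benzoxepin-8-one; 17 4,4,5,5-tetramethyl-2-[(1E)-3-methylbut-1-en-1-yl]-1,3,2-dioxaborolane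
Product: 18 (6S)-9-hydroxy-6-(2-hydroxypropan-2-yl)-11-methoxy-3-(methoxymethoxy)-10-[(1E)-3-methylbut-1-en-1-yl]-6,7-dihydro-8H-chromeno[3,2-d][1]benzoxepin-8-one
Conditions: Pd(OAc)2 (5 mol %), SPhos (10 mol %), K3PO4 (3 equiv), toluene–H2O (10:1), 80 °C
Reagents that add atoms: none
Why: Suzuki–Miyaura coupling with retention of the alkene geometry; the bulky, electron-rich SPhos ligand is chosen for the iodide flanked by OH and OMe, and the free phenol and tertiary alcohol are tolerated under aqueous phosphate.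

Step 13
Reactants: 18 (6S)-9-hydroxy-6-(2-hydroxypropan-2-yl)-11-methoxy-3-(methoxymethoxy)-10-[(1E)-3-methylbut-1-en-1-yl]-6,7-dihydro-8H-chromeno[3,2-d][1]benzoxepin-8-one
Product: 19 (6S)-3,9-dihydroxy-6-(2-hydroxypropan-2-yl)-11-methoxy-10-[(1E)-3-methylbut-1-en-1-yl]-6,7-dihydro-8H-chromeno[3,2-d][1]benzoxepin-8-one (CNP0216454.2)
Conditions: aq HCl (3 M)–MeOH (1:4), 25 to 40 °C
Reagents that add atoms: none
Why: Acid-catalysed cleavage of the aryl MOM acetal (transacetalisation to dimethoxymethane), kept dilute and near room temperature so that the tertiary alcohol and the styrene-type alkene next to the 5-OH are not ionised or cyclised.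

**Compound list**

1 | 2,4,6-trihydroxybenzaldehyde | O=Cc1c(O)cc(O)cc1O | starting material
2 | 2,6-dihydroxy-4-methoxybenzaldehyde | COc1cc(O)c(C=O)c(O)c1 | intermediate
3 | 3-bromo-4-iodophenol | Oc1ccc(I)c(Br)c1 | starting material
4 | 2-bromo-1-iodo-4-(methoxymethoxy)benzene | COCOc1ccc(I)c(Br)c1 | intermediate
5 | methyl (2S)-oxirane-2-carboxylate | COC(=O)[C@@H]1CO1 | starting material
6 | 1-[(2S)-oxiran-2-yl]ethan-1-one | CC(=O)[C@@H]1CO1 | intermediate (not isolated)
7 | 2-[(2S)-oxiran-2-yl]propan-2-ol | CC(C)(O)[C@@H]1CO1 | intermediate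
8 | (3S)-2-methylhex-5-yne-2,3-diol | CC(C)(O)[C@@H](O)CC#C | intermediate
9 | (3S)-2-hydroxy-2-methylhex-5-yn-3-yl 1H-imidazole-1-carboxylate | CC(C)(O)[C@@H](OC(=O)n1ccnc1)CC#C | intermediate (not isolated)
10 | (5S)-4,4-dimethyl-5-(prop-2-yn-1-yl)-1,3-dioxolan-2-one | C#CC[C@@H]1OC(=O)OC1(C)C | intermediate
11 | (5S)-5-{3-[2-bromo-4-(methoxymethoxy)phenyl]prop-2-yn-1-yl}-4,4-dimethyl-1,3-dioxolan-2-one | COCOc1ccc(C#CC[C@@H]2OC(=O)OC2(C)C)c(Br)c1 | intermediate
12 | 2-[2-bromo-4-(methoxymethoxy)phenyl]-3-{[(4S)-5,5-dimethyl-2-oxo-1,3-dioxolan-4-yl]methyl}-5-hydroxy-7-methoxy-4H-chromen-4-one | COc1cc2oc(-c3ccc(OCOC)cc3Br)c(C[C@@H]3OC(=O)OC3(C)C)c(=O)c2c(O)c1 | intermediate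
13 | 2-[2-bromo-4-(methoxymethoxy)phenyl]-3-[(2S)-2,3-dihydroxy-3-methylbutyl]-5-hydroxy-7-methoxy-4H-chromen-4-one | COc1cc2oc(-c3ccc(OCOC)cc3Br)c(C[C@H](O)C(C)(C)O)c(=O)c2c(O)c1 | intermediate
14 | (6S)-9-hydroxy-6-(2-hydroxypropan-2-yl)-11-methoxy-3-(methoxymethoxy)-6,7-dihydro-8H-chromeno[3,2-d][1]benzoxepin-8-one | COc1cc2oc3c(c(=O)c2c(O)c1)C[C@@H](C(C)(C)O)Oc1cc(OCOC)ccc1-3 | intermediate
15 | (6S)-9-hydroxy-6-(2-hydroxypropan-2-yl)-10-iodo-11-methoxy-3-(methoxymethoxy)-6,7-dihydro-8H-chromeno[3,2-d][1]benzoxepin-8-one | COc1cc2oc3c(c(=O)c2c(O)c1I)C[C@@H](C(C)(C)O)Oc1cc(OCOC)ccc1-3 | intermediate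
16 | 3-methylbut-1-yne | CC(C)C#C | starting material
17 | 4,4,5,5-tetramethyl-2-[(1E)-3-methylbut-1-en-1-yl]-1,3,2-dioxaborolane | CC(C)/C=C/B1OC(C)(C)C(C)(C)O1 | intermediate
18 | (6S)-9-hydroxy-6-(2-hydroxypropan-2-yl)-11-methoxy-3-(methoxymethoxy)-10-[(1E)-3-methylbut-1-en-1-yl]-6,7-dihydro-8H-chromeno[3,2-d][1]benzoxepin-8-one | COc1cc2oc3c(c(=O)c2c(O)c1/C=C/C(C)C)C[C@@H](C(C)(C)O)Oc1cc(OCOC)ccc1-3 | intermediate
19 | (6S)-3,9-dihydroxy-6-(2-hydroxypropan-2-yl)-11-methoxy-10-[(1E)-3-methylbut-1-en-1-yl]-6,7-dihydro-8H-chromeno[3,2-d][1]benzoxepin-8-one | COc1cc2oc3c(c(=O)c2c(O)c1/C=C/C(C)C)C[C@@H](C(C)(C)O)Oc1cc(O)ccc1-3 | target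

**Count**

Total steps: 13. Longest linear sequence: 10 steps (5 → 7 → 8 → 10 → 11 → 12 → 13 → 14 → 15 → 18 → 19; steps 3, 4, 5, 6, 7, 8, 9, 10, 12, 13).

**Steps most likely to fail**

Step 7 (oxidative annulation). What may go wrong: the second free hydroxyl lets the aldehyde and the 5-hydroxy-4-oxo product bind rhodium and copper as stable chelates, and the very electron-rich ring is oxidised by Cu(OAc)2, so turnover stops and the acyl rhodium loses CO instead of inserting the hindered alkyne. Fallback, setting out from 2: one hydroxyl is masked as an ester, so that the annulation runs on an ordinary, less electron-rich mono-salicylaldehyde and gives a product that cannot chelate. Pivaloyl chloride (1.0 equiv, Et3N, CH2Cl2, 0 °C) should give 2-formyl-3-hydroxy-5-methoxyphenyl 2,2-dimethylpropanoate F1. The annulation with 11 under the conditions of step 7 should then give 2-[2-bromo-4-(methoxymethoxy)phenyl]-3-{[(4S)-5,5-dimethyl-2-oxo-1,3-dioxolan-4-yl]methyl}-7-methoxy-4-oxo-4H-chromen-5-yl 2,2-dimethylpropanoate F2. K2CO3 in MeOH cleaves the pivalate and the carbonate in one operation, and the route is rejoined at diol 13.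

Step 9 (oxepine closure). What may go wrong: copper is tied up by the diol and by the 5-oxido-4-keto chelate while oxidative addition of the ortho-substituted C–Br bond is slow, so protodebromination and intermolecular phenoxide arylation take over. Fallback, setting out from alkyne 10: the ring is closed by metal-free SNAr on an aryl fluoride instead.
- Commercial 3-fluoro-4-iodophenol is protected (MOMCl, iPr2NEt) as 2-fluoro-1-iodo-4-(methoxymethoxy)benzene F3.
- Sonogashira coupling of this iodide with 10 as in step 6 should give (5S)-5-{3-[2-fluoro-4-(methoxymethoxy)phenyl]prop-2-yn-1-yl}-4,4-dimethyl-1,3-dioxolan-2-one F4.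
- Annulation with 2 as in step 7 should give 2-[2-fluoro-4-(methoxymethoxy)phenyl]-3-{[(4S)-5,5-dimethyl-2-oxo-1,3-dioxolan-4-yl]methyl}-5-hydroxy-7-methoxy-4H-chromen-4-one F5.
- Methanolysis as in step 8 should give 2-[2-fluoro-4-(methoxymethoxy)phenyl]-3-[(2S)-2,3-dihydroxy-3-methylbutyl]-5-hydroxy-7-methoxy-4H-chromen-4-one F6.
- Intramolecular SNAr of the secondary alkoxide (KOt-Bu, DMF, 60 to 80 °C) closes the oxepine and rejoins the route at 14. The fluoride is activated by the ortho chromon-2-yl group, a vinylogous acyl substituent, but only weakly, so this closure may need forcing.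

Step 10 (C6 iodination). What may go wrong: the electrophile attacks C8 of ring A or the now doubly oxygenated ring B (C3′/C5′) instead of C6, and the hindered iodide then loses iodine in the coupling of step 12. Fallback, setting out from 14: the carbon is introduced by a reaction that can only occur ortho to the phenol. Magnesium-mediated ortho-formylation (MgCl2, Et3N, paraformaldehyde, MeCN, reflux) should give (6S)-9-hydroxy-6-(2-hydroxypropan-2-yl)-11-methoxy-3-(methoxymethoxy)-8-oxo-6,7-dihydro-8H-chromeno[3,2-d][1]benzoxepine-10-carbaldehyde F7, C6 being the only free position next to the 5-OH. Julia–Kocienski olefination with 5-[(2-methylpropyl)sulfonyl]-1-phenyl-1H-tetrazole and excess KN(SiMe3)2 (DME, −60 to 25 °C; the extra base covers the two hydroxyls) should give the (E)-alkene. The route is rejoined at 18, bypassing steps 10 and 12.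

**Further compounds**

F1 | step 7 | 2-formyl-3-hydroxy-5-methoxyphenyl 2,2-dimethylpropanoate | COc1cc(O)c(C=O)c(OC(=O)C(C)(C)C)c1
F2 | step 7 | 2-[2-bromo-4-(methoxymethoxy)phenyl]-3-{[(4S)-5,5-dimethyl-2-oxo-1,3-dioxolan-4-yl]methyl}-7-methoxy-4-oxo-4H-chromen-5-yl 2,2-dimethylpropanoate | COc1cc2oc(-c3ccc(OCOC)cc3Br)c(C[C@@H]3OC(=O)OC3(C)C)c(=O)c2c(OC(=O)C(C)(C)C)c1
F3 | step 9 | 2-fluoro-1-iodo-4-(methoxymethoxy)benzene | COCOc1ccc(I)c(F)c1
F4 | step 9 | (5S)-5-{3-[2-fluoro-4-(methoxymethoxy)phenyl]prop-2-yn-1-yl}-4,4-dimethyl-1,3-dioxolan-2-one | COCOc1ccc(C#CC[C@@H]2OC(=O)OC2(C)C)c(F)c1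
F5 | step 9 | 2-[2-fluoro-4-(methoxymethoxy)phenyl]-3-{[(4S)-5,5-dimethyl-2-oxo-1,3-dioxolan-4-yl]methyl}-5-hydroxy-7-methoxy-4H-chromen-4-one | COc1cc2oc(-c3ccc(OCOC)cc3F)c(C[C@@H]3OC(=O)OC3(C)C)c(=O)c2c(O)c1
F6 | step 9 | 2-[2-fluoro-4-(methoxymethoxy)phenyl]-3-[(2S)-2,3-dihydroxy-3-methylbutyl]-5-hydroxy-7-methoxy-4H-chromen-4-one | COc1cc2oc(-c3ccc(OCOC)cc3F)c(C[C@H](O)C(C)(C)O)c(=O)c2c(O)c1
F7 | step 10 | (6S)-9-hydroxy-6-(2-hydroxypropan-2-yl)-11-methoxy-3-(methoxymethoxy)-8-oxo-6,7-dihydro-8H-chromeno[3,2-d][1]benzoxepine-10-carbaldehyde | COc1cc2oc3c(c(=O)c2c(O)c1C=O)C[C@@H](C(C)(C)O)Oc1cc(OCOC)ccc1-3
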